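All runs are simulated with made-up constants.

**Late times.** Late in Sunday's run D reads 0.4 % at 15.0 min, and late in Saturday's run 0 % at 15.0 min. So we look for the height and time of an early peak.

| setting | Sunday's | Saturday's | Tuesday's | flask |
|---|---|---|---|---|
| Q | 0.010 M (fed, over 2.0 min) | 0.010 M (fed, over 2.0 min) | 0.015 M (fed, over 2.0 min) | 0.010 M (fed, over 2.0 min) |
| Z | 0.13 mM | 0.30 mM | 0.20 mM | 0.20 mM |
| remark | run made earlier; the fed solution adds 0.20 times the starting volume | run made earlier; the fed solution adds 0.20 times the starting volume | run made earlier; the fed solution adds 0.20 times the starting volume | the fed solution adds 0.20 times the starting volume |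
| time |  |  |  | 1.0 h |

- Sunday's (time / min: D / %): 0.500: 0.9; 1.33: 9.2; 3.00: 13.3; 6.00: 6.2; 15.0: 0.4; 40.0: 0.5
- Saturday's (time / min: D / %): 0.500: 1.9; 1.33: 9.1; 3.00: 7.2; 6.00: 2.7; 15.0: 0; 40.0: 0.9
- Tuesday's (time / min: D / %): 0.500: 2.6; 1.50: 7.6; 5.00: 7.3; 12.0: 0; 40.0: 0.5

(scatter of a reading: 1 percentage point)

- every charge counts on the volume at the start, and the solution that is fed holds the whole dose
- the numbers in the tables scatter by 1 percentage point (one standard deviation)
- steps thought possible: Q <-> D; D <-> E; E + Z <-> G + Z; G + Z <-> Q + Z; Z + D -> Z + L
- percentages count the whole charge, also what has not yet gone in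

* time up to 1.0 h at which D stands highest, in min
* the amount of D, in percent of the Q charged, at that time

**Two extremes.** Take the loss of D that grows with Z as pseudo-first-order in D, with Z held as charged. In one extreme version this loss is slow beside the feed, and the peak does not depend on Z. In the other it is fast, D sits at supply over loss, and the peak falls in inverse proportion to Z. The highest readings of Sunday's and Saturday's runs, 13.3 % and 9.1 %, differ by a factor of 1.46, less than the factor 2.31 in Z, so these two runs lie between the extremes, and we place the flask, with its Z between theirs, there too.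

**The drag.** Between them we write the reciprocal of the peak, taken as a fraction of the Q charged, as a part free of Z plus a part growing with Z. The drag, the rise of that reciprocal per millimole per litre of Z, is read from those two readings as 20.4 /mM, with their scatter. We keep Sunday's reading as the large thing and compute the correction for Z at 0.20 mM. That gives our own peak of 11.2 %, which we place in time between those two readings, at 1.33 min and 3.00 min.

**The forecast.** It says 11.5 % at 2.4 min, holding that “the peak must fall near the end of the feed”. Its height stands slightly above ours.

**The flask.** The flask gives 12.6 % at 2.26 min.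

    Q ⇌ D (K = 0.360, k = 0.0140 /s)
    D ⇌ E (K = 0.260, k = 0.120 /s)
    E + Z ⇌ G + Z, rate k3*[Z]*[E] forward; the back reaction follows from the equilibrium constant (K = 0.320, k = 1800 /M/s)
    G + Z ⇌ Q + Z, rate k4*[Z]*[G] forward; the back reaction follows from the equilibrium constant (k = 41.0 /M/s)
    Z + D → Z + L (k = 160 /M/s)

The drag of 20.4 /mM gave 11.2 % for this flask. For a neighbour with 0.0800 mM of Z it gives 15.4 %, where the neighbour reaches 17.4 %. In the flask, at 2 min, as the feed ended, Q stood at 64.8 %, D at 12.0 % and L at 19.2 % of the Q charged, with Z at 100 % of its own charge. Then Z + D into Z + L kept running while Q fed D, and at 0.500 h D stood at 0 % and L at >99.9 %.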